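**Retrosynthetic overview**
1. Kazinol K ⇐ chromene ketone 21 (MOM removal; C=O → CH2) ⇐ catechol ketone 17 (propargyl ether on the C8a oxygen, Claisen cascade onto C4a).
2. The strategy rests on ring B (chromene carbons C4a, C5, C6, C7, C8, C8a): a catechol with its oxygens on C8 and C8a, the prenyl group on C5 and the three-carbon linker on C6. It is cut across C4a–C5 and C6–C7 into 2,3-bis(trimethylsilyloxy)butadiene 14 and ynone 12.
3. Ynone 12 ⇐ Weinreb amide 9 + 5-methylhex-4-en-1-yne 10; 9 ⇐ ring-A aldehyde 6 (Wittig, conjugate reduction); 6 ⇐ 2,4-dihydroxybenzaldehyde by an aryl prenyl ether Claisen shift to C5.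
4. Ring order: ring A is bought, ring B is made by the [4+2]/dehydrogenation, and the pyran ring is closed last on ring B.

Key step: step 11

Remark: Kazinol K has no stereocentre; the only stereo-elements on the way are the (E)-alkene of 7 (removed in step 6) and a racemic carbon in the transient 23 (removed in step 15).

**Route**

Step 1
Reactants: 1 2,4-dihydroxybenzaldehyde; 2 prenyl bromide (1-bromo-3-methylbut-2-ene)
Product: 3 2-hydroxy-4-(3-methylbut-2-enyloxy)benzaldehyde
Conditions: K2CO3 (1.0 equiv), acetone, rt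
Reagents that add atoms: none
Why: Williamson ether synthesis; the 2-OH is held in a hydrogen bond to the aldehyde and is the poorer nucleophile, so mono-alkylation should occur at the 4-OH.

Step 2
Reactants: 3 2-hydroxy-4-(3-methylbut-2-enyloxy)benzaldehyde
Product: 4 2-(methoxymethoxy)-4-(3-methylbut-2-enyloxy)benzaldehyde
Conditions: MOMCl, iPr2NEt, CH2Cl2, 0 °C → 40 °C
Reagents that add atoms: chloromethyl methyl ether (COCCl)
Why: O-alkylation of the phenol to its methoxymethyl acetal; capping this oxygen removes the chelate that would otherwise steer the coming Claisen shift to C3.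

Step 3
Reactants: 4 2-(methoxymethoxy)-4-(3-methylbut-2-enyloxy)benzaldehyde
Product: 5 4-hydroxy-2-(methoxymethoxy)-5-(2-methylbut-3-en-2-yl)benzaldehyde
Conditions: EtOH/H2O 4:1, 2,6-lutidine (0.2 equiv), 130 °C, sealed tube
Reagents that add atoms: none
Why: Aromatic Claisen rearrangement ([3,3] shift, then rearomatising enolisation) should place the 1,1-dimethylallyl group on C5, because C3 lies between two oxygen substituents; the aqueous medium speeds the shift at a temperature that holds back secondary rearrangement, and lutidine keeps the medium from becoming acidic toward the MOM acetal.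

Step 4
Reactants: 5 4-hydroxy-2-(methoxymethoxy)-5-(2-methylbut-3-en-2-yl)benzaldehyde
Product: 6 2,4-bis(methoxymethoxy)-5-(2-methylbut-3-en-2-yl)benzaldehyde
Conditions: MOMCl, iPr2NEt, CH2Cl2, 40 °C
Reagents that add atoms: chloromethyl methyl ether (COCCl)
Why: MOM ether formation on the acidic para-formyl phenol, which also shuts off any later cyclisation of this phenol onto the neighbouring vinyl group.

Step 5
Reactants: 6 2,4-bis(methoxymethoxy)-5-(2-methylbut-3-en-2-yl)benzaldehyde
Product: 7 methyl (E)-3-[2,4-bis(methoxymethoxy)-5-(2-methylbut-3-en-2-yl)phenyl]prop-2-enoate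
Conditions: Ph3P=CHCO2Me, toluene, 90 °C
Reagents that add atoms: methyl (triphenylphosphoranylidene)acetate (COC(=O)C=P(c1ccccc1)(c1ccccc1)c1ccccc1)
Why: Wittig olefination with a stabilised ylide should give the (E)-cinnamate; the alkene geometry is immaterial because the double bond is reduced next.

Step 6
Reactants: 7 methyl (E)-3-[2,4-bis(methoxymethoxy)-5-(2-methylbut-3-en-2-yl)phenyl]prop-2-enoate
Product: 8 methyl 3-[2,4-bis(methoxymethoxy)-5-(2-methylbut-3-en-2-yl)phenyl]propanoate
Conditions: Mg turnings (excess), MeOH, 0 °C → rt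
Reagents that add atoms: none
Why: Dissolving-metal conjugate reduction with magnesium in methanol reduces only the ester-conjugated C=C by electron transfer, so the isolated vinyl group, which hydrogenation would not spare, is left intact.

Step 7
Reactants: 8 methyl 3-[2,4-bis(methoxymethoxy)-5-(2-methylbut-3-en-2-yl)phenyl]propanoate
Product: 9 3-[2,4-bis(methoxymethoxy)-5-(2-methylbut-3-en-2-yl)phenyl]-N-methoxy-N-methylpropanamide
Conditions: MeNH(OMe)·HCl, iPrMgCl, THF, −20 °C → 0 °C
Reagents that add atoms: N,O-dimethylhydroxylamine hydrochloride (CNOC.Cl)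
Why: Direct aminolysis of the ester by the chloromagnesium amide (Weinreb amide synthesis) under basic conditions that leave the MOM acetals untouched.

Step 8
Reactants: 2 prenyl bromide
Product: 10 5-methylhex-4-en-1-yne
Conditions: HC≡CMgBr, CuCl (5 mol%), THF, 0 °C → rt; fractional distillation
Reagents that add atoms: ethynylmagnesium bromide (C#C[Mg]Br)
Why: CuCl-catalysed coupling of an alkynyl Grignard reagent with an allylic bromide (substitution at the primary carbon) should give the skipped 1,4-enyne, the minor branched isomer being removed by distillation.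

Step 9
Reactants: 9 3-[2,4-bis(methoxymethoxy)-5-(2-methylbut-3-en-2-yl)phenyl]-N-methoxy-N-methylpropanamide; 10 5-methylhex-4-en-1-yne
Product: 12 1-[2,4-bis(methoxymethoxy)-5-(2-methylbut-3-en-2-yl)phenyl]-8-methylnon-7-en-4-yn-3-one, via lithium acetylide 11 (not isolated)
Conditions: 10, n-BuLi, THF, −78 °C; then 9, −78 °C → −20 °C; cold sat. aq. NH4Cl
Reagents that add atoms: none
Why: Weinreb ketone synthesis: the acetylide adds once because the chelated adduct does not collapse before the quench, and the cold, mildly acidic quench keeps the released amine from adding to the ynone and the doubly activated CH2 from isomerising.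

Step 10
Reactants: 13 butane-2,3-dione
Product: 14 2,3-bis(trimethylsilyloxy)buta-1,3-diene
Conditions: TMSOTf (2.2 equiv), Et3N (2.5 equiv), Et2O, 0 °C → rt; distillation
Reagents that add atoms: trimethylsilyl trifluoromethanesulfonate (C[Si](C)(C)OS(=O)(=O)C(F)(F)F)
Why: Double O-silylation of the diketone through its enol forms (silyl enol ether formation with a silyl triflate and amine base) gives the symmetric diene.

Step 11
Reactants: 12 1-[2,4-bis(methoxymethoxy)-5-(2-methylbut-3-en-2-yl)phenyl]-8-methylnon-7-en-4-yn-3-one; 14 2,3-bis(trimethylsilyloxy)buta-1,3-diene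
Product: 17 3-[2,4-bis(methoxymethoxy)-5-(2-methylbut-3-en-2-yl)phenyl]-1-[4,5-dihydroxy-2-(3-methylbut-2-enyl)phenyl]propan-1-one, via cycloadduct 15 (not isolated), via bis(trimethylsilyl) ether 16 (not isolated)
Conditions: 14 (4 equiv), BHT (cat.), toluene, 150 °C, sealed tube; evaporate excess 14; DDQ (1.05 equiv), toluene, 0 °C → rt; then MeOH, citric acid (cat.), rt
Reagents that add atoms: none
Why: A concerted thermal [4+2] cycloaddition joins the termini of the electron-rich diene 14 to the two alkyne carbons of 12, whose LUMO is lowered by the ketone, and gives the 1,2-bis(silyloxy)cyclohexa-1,4-diene 15; DDQ then takes a hydride from a doubly allylic ring CH2, proton loss gives arene 16, and methanolysis of the two aryl O–Si bonds frees catechol 17. The closest known reaction type is the Diels–Alder benzannulation of 2,3-bis(silyloxy)butadienes with acetylenic esters and ketones followed by dehydrogenation to catechol derivatives. Ring B is closed as a six-membered carbocycle by intermolecular [4+2] annulation (four diene carbons plus two alkyne carbons), the new bonds being the later C4a–C5 and C6–C7. No stereocentre is created, because the two ring CH2 groups of 15 become aromatic CH. Only chemoselectivity is needed: the diene is symmetric so both orientations give the same adduct, the ynone is the sole electron-poor π bond while the prenyl and vinyl alkenes are unactivated, and the ketone ends up on the carbon that becomes C6, para to the future C8a oxygen. Strictly aprotic conditions before the oxidation keep the enediol bis-silyl ether from tautomerising and losing silanol, and one equivalent of DDQ added after removal of excess 14 should leave the benzylic and allylic CH2 groups alone.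

Step 12
Reactants: 17 3-[2,4-bis(methoxymethoxy)-5-(2-methylbut-3-en-2-yl)phenyl]-1-[4,5-dihydroxy-2-(3-methylbut-2-enyl)phenyl]propan-1-one
Product: 18 3-[2,4-bis(methoxymethoxy)-5-(2-methylbut-3-en-2-yl)phenyl]-1-[5-hydroxy-4-(2-methylbut-3-yn-2-yloxy)-2-(3-methylbut-2-enyl)phenyl]propan-1-one
Conditions: 3-chloro-3-methylbut-1-yne (1.1 equiv), DBU (1.0 equiv), CuCl2·2H2O (1 mol%), MeCN, 0 °C, Ar
Reagents that add atoms: 3-chloro-3-methylbut-1-yne (C#CC(C)(C)Cl)
Why: Copper-catalysed propargylic O-alkylation of a phenoxide; with one equivalent of base only the phenol para to the ketone (the more acidic one, as in 4-O-selective alkylation of 3,4-dihydroxyaryl carbonyl compounds) is ionised, so the ether should form on the future C8a oxygen.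

Step 13
Reactants: 18 3-[2,4-bis(methoxymethoxy)-5-(2-methylbut-3-en-2-yl)phenyl]-1-[5-hydroxy-4-(2-methylbut-3-yn-2-yloxy)-2-(3-methylbut-2-enyl)phenyl]propan-1-one
Product: 21 3-[2,4-bis(methoxymethoxy)-5-(2-methylbut-3-en-2-yl)phenyl]-1-[8-hydroxy-2,2-dimethyl-5-(3-methylbut-2-enyl)-2H-chromen-6-yl]propan-1-one, via ortho-allenylphenol 19 (not isolated), via ortho-quinone methide 20 (not isolated)
Conditions: o-xylene, 140 °C, Ar
Reagents that add atoms: none
Why: Thermal aryl propargyl ether Claisen rearrangement: the [3,3] shift can end productively only on the free ortho carbon (the other ortho position carries the OH), enolisation gives 19, a 1,5-hydrogen shift gives 20, and oxa-6π electrocyclisation closes the 2,2-dimethylpyran ring.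

Step 14
Reactants: 21 3-[2,4-bis(methoxymethoxy)-5-(2-methylbut-3-en-2-yl)phenyl]-1-[8-hydroxy-2,2-dimethyl-5-(3-methylbut-2-enyl)-2H-chromen-6-yl]propan-1-one
Product: 22 N'-tosylhydrazone of ketone 21 (E/Z mixture at C=N)
Conditions: TsNHNH2 (1.5 equiv), EtOH, 70 °C
Reagents that add atoms: p-toluenesulfonyl hydrazide (Cc1ccc(S(=O)(=O)NN)cc1)
Why: Condensation of the aryl alkyl ketone with a sulfonyl hydrazide (hydrazone formation) needs no added acid, so the acetals, the chromene and the prenyl group are not exposed to it.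

Step 15
Reactants: 22 N'-tosylhydrazone of ketone 21
Product: 24 6-{3-[2,4-bis(methoxymethoxy)-5-(2-methylbut-3-en-2-yl)phenyl]propyl}-2,2-dimethyl-5-(3-methylbut-2-enyl)-2H-chromen-8-ol, via N-boryl hydrazide 23 (not isolated)
Conditions: catecholborane (3 equiv), CHCl3, 0 °C → rt; then NaOAc·3H2O, 60 °C
Reagents that add atoms: none
Why: Caglioti-type tosylhydrazone reduction with catecholborane: hydroboration of the C=N bond gives 23, and acetate then triggers loss of sulfinate and N2 to leave the CH2 group; no benzylic cation is formed that the neighbouring prenyl alkene could trap, and the alkenes and MOM acetals should be tolerated.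

Step 16
Reactants: 24 6-{3-[2,4-bis(methoxymethoxy)-5-(2-methylbut-3-en-2-yl)phenyl]propyl}-2,2-dimethyl-5-(3-methylbut-2-enyl)-2H-chromen-8-ol
Product: 25 Kazinol K
Conditions: 3 M aq. HCl, MeOH, rt → 40 °C
Reagents that add atoms: none
Why: Acid-catalysed acetal exchange removes both aryl MOM groups; dilute acid at mild temperature should spare the chromene, the prenyl group and the vinyl group next to the liberated phenol.

**Compound list**
1 | 2,4-dihydroxybenzaldehyde | O=Cc1ccc(O)cc1O | starting material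
2 | prenyl bromide (1-bromo-3-methylbut-2-ene) | CC(C)=CCBr | starting material
3 | 2-hydroxy-4-(3-methylbut-2-enyloxy)benzaldehyde | O=Cc1ccc(OCC=C(C)C)cc1O | intermediate
4 | 2-(methoxymethoxy)-4-(3-methylbut-2-enyloxy)benzaldehyde | COCOc1cc(OCC=C(C)C)ccc1C=O | intermediate
5 | 4-hydroxy-2-(methoxymethoxy)-5-(2-methylbut-3-en-2-yl)benzaldehyde | COCOc1cc(O)c(C(C)(C)C=C)cc1C=O | intermediate
6 | 2,4-bis(methoxymethoxy)-5-(2-methylbut-3-en-2-yl)benzaldehyde | COCOc1cc(OCOC)c(C(C)(C)C=C)cc1C=O | intermediate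
7 | methyl (E)-3-[2,4-bis(methoxymethoxy)-5-(2-methylbut-3-en-2-yl)phenyl]prop-2-enoate | COC(=O)/C=C/c1cc(C(C)(C)C=C)c(OCOC)cc1OCOC | intermediate
8 | methyl 3-[2,4-bis(methoxymethoxy)-5-(2-methylbut-3-en-2-yl)phenyl]propanoate | COC(=O)CCc1cc(C(C)(C)C=C)c(OCOC)cc1OCOC | intermediate
9 | 3-[2,4-bis(methoxymethoxy)-5-(2-methylbut-3-en-2-yl)phenyl]-N-methoxy-N-methylpropanamide | CON(C)C(=O)CCc1cc(C(C)(C)C=C)c(OCOC)cc1OCOC | intermediate
10 | 5-methylhex-4-en-1-yne | C#CCC=C(C)C | intermediate
11 | lithium 5-methylhex-4-en-1-yn-1-ide (formed in the flask) | [Li]C#CCC=C(C)C | intermediate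
12 | 1-[2,4-bis(methoxymethoxy)-5-(2-methylbut-3-en-2-yl)phenyl]-8-methylnon-7-en-4-yn-3-one | CC(C)=CCC#CC(=O)CCc1cc(C(C)(C)C=C)c(OCOC)cc1OCOC | intermediate
13 | butane-2,3-dione | CC(=O)C(C)=O | starting material
14 | 2,3-bis(trimethylsilyloxy)buta-1,3-diene | C=C(O[Si](C)(C)C)C(=C)O[Si](C)(C)C | intermediate
15 | cycloadduct: 3-[2,4-bis(methoxymethoxy)-5-(2-methylbut-3-en-2-yl)phenyl]-1-[2-(3-methylbut-2-enyl)-4,5-bis(trimethylsilyloxy)cyclohexa-1,4-dien-1-yl]propan-1-one (formed in the flask) | CC(C)=CCC1=C(C(=O)CCc2cc(C(C)(C)C=C)c(OCOC)cc2OCOC)CC(O[Si](C)(C)C)=C(O[Si](C)(C)C)C1 | intermediate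
16 | 3-[2,4-bis(methoxymethoxy)-5-(2-methylbut-3-en-2-yl)phenyl]-1-[2-(3-methylbut-2-enyl)-4,5-bis(trimethylsilyloxy)phenyl]propan-1-one (formed in the flask) | CC(C)=CCc1cc(O[Si](C)(C)C)c(O[Si](C)(C)C)cc1C(=O)CCc1cc(C(C)(C)C=C)c(OCOC)cc1OCOC | intermediate
17 | 3-[2,4-bis(methoxymethoxy)-5-(2-methylbut-3-en-2-yl)phenyl]-1-[4,5-dihydroxy-2-(3-methylbut-2-enyl)phenyl]propan-1-one | CC(C)=CCc1cc(O)c(O)cc1C(=O)CCc1cc(C(C)(C)C=C)c(OCOC)cc1OCOC | intermediate
18 | 3-[2,4-bis(methoxymethoxy)-5-(2-methylbut-3-en-2-yl)phenyl]-1-[5-hydroxy-4-(2-methylbut-3-yn-2-yloxy)-2-(3-methylbut-2-enyl)phenyl]propan-1-one | CC(C)=CCc1cc(OC(C)(C)C#C)c(O)cc1C(=O)CCc1cc(C(C)(C)C=C)c(OCOC)cc1OCOC | intermediate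
19 | 3-[2,4-bis(methoxymethoxy)-5-(2-methylbut-3-en-2-yl)phenyl]-1-[4,5-dihydroxy-3-(3-methylbuta-1,2-dienyl)-2-(3-methylbut-2-enyl)phenyl]propan-1-one (formed in the flask) | CC(C)=CCc1c(C=C=C(C)C)c(O)c(O)cc1C(=O)CCc1cc(C(C)(C)C=C)c(OCOC)cc1OCOC | intermediate
20 | ortho-quinone methide: 4-{3-[2,4-bis(methoxymethoxy)-5-(2-methylbut-3-en-2-yl)phenyl]propanoyl}-2-hydroxy-5-(3-methylbut-2-enyl)-6-(3-methylbut-2-enylidene)cyclohexa-2,4-dien-1-one (formed in the flask) | CC(C)=CCC1=C(C(=O)CCc2cc(C(C)(C)C=C)c(OCOC)cc2OCOC)C=C(O)C(=O)C1=CC=C(C)C | intermediate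
21 | 3-[2,4-bis(methoxymethoxy)-5-(2-methylbut-3-en-2-yl)phenyl]-1-[8-hydroxy-2,2-dimethyl-5-(3-methylbut-2-enyl)-2H-chromen-6-yl]propan-1-one | CC(C)=CCc1c2C=CC(C)(C)Oc2c(O)cc1C(=O)CCc1cc(C(C)(C)C=C)c(OCOC)cc1OCOC | intermediate
22 | N'-tosylhydrazone of ketone 21 (E/Z mixture at C=N) | CC(C)=CCc1c2C=CC(C)(C)Oc2c(O)cc1C(CCc1cc(C(C)(C)C=C)c(OCOC)cc1OCOC)=NNS(=O)(=O)c1ccc(C)cc1 | intermediate
23 | N-(1,3,2-benzodioxaborol-2-yl) tosylhydrazide from hydroboration of 22, phenol carried as its catecholboryl ester, racemic at the new N-bearing carbon (formed in the flask) | CC(C)=CCc1c2C=CC(C)(C)Oc2c(OB3Oc4ccccc4O3)cc1C(CCc1cc(C(C)(C)C=C)c(OCOC)cc1OCOC)N(B1Oc2ccccc2O1)NS(=O)(=O)c1ccc(C)cc1 | intermediate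
24 | 6-{3-[2,4-bis(methoxymethoxy)-5-(2-methylbut-3-en-2-yl)phenyl]propyl}-2,2-dimethyl-5-(3-methylbut-2-enyl)-2H-chromen-8-ol | CC(C)=CCc1c2C=CC(C)(C)Oc2c(O)cc1CCCc1cc(C(C)(C)C=C)c(OCOC)cc1OCOC | intermediate
25 | Kazinol K | C=CC(C)(C)c1cc(CCCc2cc(O)c3c(c2CC=C(C)C)C=CC(C)(C)O3)c(O)cc1O | target

**Step count**
Total: 16 steps. Longest linear sequence: 14 steps (steps 1–7, 9, 11–16, from 2,4-dihydroxybenzaldehyde).

**Steps most likely to fail**

Step 11 (benzannulation). The β-alkyl ynone may add too slowly, so that at the temperature needed the skipped enyne unit isomerises toward a conjugated allenyl or dienyl ketone; the enediol bis-silyl ether may also tautomerise and lose silanol before it is oxidised. Fallback, setting out from Weinreb amide 9 and coming back at 17: ring B is taken from an aromatic catechol and joined to the chain by aryl-metal acylation. Commercial 4,5-dibromobenzene-1,2-diol is silylated (TBSCl, imidazole, DMF) to 1,2-dibromo-4,5-bis(tert-butyldimethylsilyloxy)benzene F1. Exchange of one bromine for magnesium (iPrMgCl·LiCl, THF, −15 °C), then CuI catalysis and prenyl bromide 2, should give 1-bromo-2-(3-methylbut-2-enyl)-4,5-bis(tert-butyldimethylsilyloxy)benzene F2. Bromine–lithium exchange (n-BuLi, THF, −78 °C) and addition of 9 should give the bis-silyl ketone F3, and TBAF buffered with AcOH (THF, 0 °C) removes both silyl groups to give 17.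

Step 3 (ring-A Claisen shift). The shift may go to C3 instead of C5, the ether may ionise and lose the prenyl group, the first-formed phenol may rearrange further or cyclise onto the new vinyl group, or the MOM acetal may hydrolyse in the hot aqueous medium. Fallback, setting out from 1 and coming back at 6: the tertiary allyl group is introduced by cross-coupling instead of by rearrangement. Bromination of 1 (Br2, AcOH, rt) gives 5-bromo-2,4-dihydroxybenzaldehyde F4, and MOMCl/iPr2NEt gives 5-bromo-2,4-bis(methoxymethoxy)benzaldehyde F5. A γ-selective Suzuki–Miyaura coupling of F5 with 3,3-dimethylallylboronic acid pinacol ester (Pd(OAc)2, a bulky dialkylbiarylphosphine of the kind known to favour the branched isomer, K3PO4, THF/H2O) should then give 6 directly.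

Step 15 (deoxygenation). Hydride delivery to the hindered, electron-rich hydrazone may be incomplete, or the hydrazone may eliminate to a styrene-type alkene instead of giving the methylene group. Fallback, setting out from 21 and coming back at 25: the ketone is removed by hydride displacement of a benzylic leaving group under basic conditions. The C8 phenol is protected (MOMCl, iPr2NEt) to give the tris-MOM ketone F6, and NaBH4 in MeOH gives the racemic benzylic alcohol F7. MsCl/Et3N in THF at −20 °C should give the racemic benzylic chloride F8, which is treated in the same flask with LiEt3BH to give the tris-MOM propane F9. The acid methanolysis of step 16 then removes all three MOM groups and gives 25.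

**Further compounds**
F1 | step 11 | 1,2-dibromo-4,5-bis(tert-butyldimethylsilyloxy)benzene | CC(C)(C)[Si](C)(C)Oc1cc(Br)c(Br)cc1O[Si](C)(C)C(C)(C)C
F2 | step 11 | 1-bromo-2-(3-methylbut-2-enyl)-4,5-bis(tert-butyldimethylsilyloxy)benzene | CC(C)=CCc1cc(O[Si](C)(C)C(C)(C)C)c(O[Si](C)(C)C(C)(C)C)cc1Br
F3 | step 11 | 3-[2,4-bis(methoxymethoxy)-5-(2-methylbut-3-en-2-yl)phenyl]-1-[4,5-bis(tert-butyldimethylsilyloxy)-2-(3-methylbut-2-enyl)phenyl]propan-1-one | CC(C)=CCc1cc(O[Si](C)(C)C(C)(C)C)c(O[Si](C)(C)C(C)(C)C)cc1C(=O)CCc1cc(C(C)(C)C=C)c(OCOC)cc1OCOC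
F4 | step 3 | 5-bromo-2,4-dihydroxybenzaldehyde | O=Cc1cc(Br)c(O)cc1O
F5 | step 3 | 5-bromo-2,4-bis(methoxymethoxy)benzaldehyde | COCOc1cc(OCOC)c(Br)cc1C=O
F6 | step 15 | 3-[2,4-bis(methoxymethoxy)-5-(2-methylbut-3-en-2-yl)phenyl]-1-[8-(methoxymethoxy)-2,2-dimethyl-5-(3-methylbut-2-enyl)-2H-chromen-6-yl]propan-1-one | CC(C)=CCc1c2C=CC(C)(C)Oc2c(OCOC)cc1C(=O)CCc1cc(C(C)(C)C=C)c(OCOC)cc1OCOC
F7 | step 15 | racemic 3-[2,4-bis(methoxymethoxy)-5-(2-methylbut-3-en-2-yl)phenyl]-1-[8-(methoxymethoxy)-2,2-dimethyl-5-(3-methylbut-2-enyl)-2H-chromen-6-yl]propan-1-ol | CC(C)=CCc1c2C=CC(C)(C)Oc2c(OCOC)cc1C(O)CCc1cc(C(C)(C)C=C)c(OCOC)cc1OCOC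
F8 | step 15 | racemic 6-{1-chloro-3-[2,4-bis(methoxymethoxy)-5-(2-methylbut-3-en-2-yl)phenyl]propyl}-8-(methoxymethoxy)-2,2-dimethyl-5-(3-methylbut-2-enyl)-2H-chromene | CC(C)=CCc1c2C=CC(C)(C)Oc2c(OCOC)cc1C(Cl)CCc1cc(C(C)(C)C=C)c(OCOC)cc1OCOC
F9 | step 15 | 6-{3-[2,4-bis(methoxymethoxy)-5-(2-methylbut-3-en-2-yl)phenyl]propyl}-8-(methoxymethoxy)-2,2-dimethyl-5-(3-methylbut-2-enyl)-2H-chromene | CC(C)=CCc1c2C=CC(C)(C)Oc2c(OCOC)cc1CCCc1cc(C(C)(C)C=C)c(OCOC)cc1OCOC
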